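**Plan**
- Retrosynthesis: the two MOM ethers and a dithioketal masking C4 are removed last. Ring C is then cut at C3–C4 and at O1–C8a, giving a ring A 2-aryl-1,3-dithiane with fluorine on C8a and the (R)-epoxide of ring B. The dithiane and the geranyl group go back to two directed metalations of 5-fluororesorcinol bis-MOM ether.
- Enabling feature: the carbonyl carbon C4 sits on C4a, ortho to the O1-bearing C8a, and C8–H lies between C8a and the oxygenated C7. C4 can therefore act as a dithiane acyl anion towards C3 of the epoxide, and the C2 alkoxide set free can close onto a C8/C8a aryne made from the C8a fluoride.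
- Forward order: ring A is dressed (geranyl at C6, dithiane at C4a), the ring B epoxide is made, the key step joins both and closes ring C, then ketone and phenols are unmasked.
- Stereochemistry: C2 comes from an asymmetric transfer hydrogenation ((R)-chlorohydrin, then (R)-epoxide). Its C–O bond is never broken, so it becomes (2S) in the flavanone. The E alkene comes in with geranyl bromide.

Key step: step 6

Remark: "geranyl" stands for (2E)-3,7-dimethylocta-2,6-dien-1-yl and MOM for methoxymethyl. Compounds 1, 3, 7 and 12 are taken as commercial. Flavanone numbering (O1, C2, C3, C4, C4a, C5 to C8, C8a) is used for ring positions, also in the precursors.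

Step 1
Reactants: 1 5-fluorobenzene-1,3-diol
Product: 2 1-fluoro-3,5-bis(methoxymethoxy)benzene
Conditions: NaH, MOMCl, DMF, 0 °C to rt
Reagents that add atoms: chloromethyl methyl ether (MOMCl), COCCl
Why: Double Williamson etherification of the bis-phenoxide; MOM is chosen because it directs both later ortho-metalations, tolerates organolithium and amide bases, and leaves under mild acid.

Step 2
Reactants: 2 1-fluoro-3,5-bis(methoxymethoxy)benzene; 3 geranyl bromide
Product: 6 5-fluoro-2-geranyl-1,3-bis(methoxymethoxy)benzene, via aryllithium 4 (not isolated), via arylcopper 5 (not isolated)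
Conditions: n-BuLi, TMEDA, THF, −78 to −40 °C; CuI, −40 °C; then 3, −40 °C to rt
Reagents that add atoms: none
Why: Directed ortho-metalation should take the carbon flanked by both acetal oxygens (double coordination of lithium), and the arylcopper formed with CuI should be allylated at the primary carbon of geranyl bromide (SN2), so the E double bond is carried over unchanged and no stereocentre is formed.

Step 3
Reactants: 6 5-fluoro-2-geranyl-1,3-bis(methoxymethoxy)benzene; 7 1,3-dithiane
Product: 11 2-[6-fluoro-3-geranyl-2,4-bis(methoxymethoxy)phenyl]-1,3-dithiane, via 2-chloro-1,3-dithiane 8 (not isolated), via aryllithium 9 (not isolated), via arylmagnesium bromide 10 (not isolated)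
Conditions: flask A: 7, N-chlorosuccinimide, toluene, rt; flask B: 6, n-BuLi, TMEDA, THF, −78 °C, then MgBr2·OEt2; B into A, −78 to 0 °C
Reagents that add atoms: none
Why: A second directed ortho-metalation takes the only remaining kind of ring hydrogen (flanked by fluorine and an acetal oxygen, both such positions being equivalent), exchange to magnesium stops loss of LiF, and the aryl Grignard reagent substitutes chloride in 2-chloro-1,3-dithiane (a formyl cation equivalent from alpha-chlorination of 1,3-dithiane), which installs the masked C4 without acid and so spares the MOM ethers.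

Step 4
Reactants: 12 2-chloro-1-(3,4-dimethoxyphenyl)ethan-1-one
Product: 13 (1R)-2-chloro-1-(3,4-dimethoxyphenyl)ethan-1-ol
Conditions: Cp*RhCl[(S,S)-TsDPEN] (cat.), HCO2H/Et3N (5:2), EtOAc, rt
Reagents that add atoms: none
Why: Noyori-type asymmetric transfer hydrogenation, in which the (S,S)-TsDPEN metal hydride should deliver hydride to the ketone face that gives the (R)-chlorohydrin (the usual facial sense for aryl ketones, named R here because CH2Cl outranks the aryl group); this sets the only stereocentre of the route.

Step 5
Reactants: 13 (1R)-2-chloro-1-(3,4-dimethoxyphenyl)ethan-1-ol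
Product: 14 (2R)-2-(3,4-dimethoxyphenyl)oxirane
Conditions: NaOH (2 M aq), THF, 0 °C to rt; used crude
Reagents that add atoms: none
Why: Intramolecular Williamson reaction (SN2 of the alkoxide at CH2Cl) that does not touch the stereocentre, so the (R)-epoxide should result, and the basic medium protects this acid-sensitive, electron-rich epoxide.

Step 6
Reactants: 11 2-[6-fluoro-3-geranyl-2,4-bis(methoxymethoxy)phenyl]-1,3-dithiane; 14 (2R)-2-(3,4-dimethoxyphenyl)oxirane
Product: 20 (2S)-2-(3,4-dimethoxyphenyl)-6-geranyl-5,7-bis(methoxymethoxy)spiro[chromane-4,2'-[1,3]dithiane], via 2-lithiodithiane 15 (not isolated), via lithium alkoxide 16 (not isolated), via ring-lithiated alkoxide 17 (not isolated), via aryne 18 (not isolated), via 8-lithiochromane 19 (not isolated)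
Conditions: n-BuLi, THF, −78 °C; then 14, −78 to 0 °C; then LiTMP, −78 °C to rt; NH4Cl (aq)
Reagents that add atoms: none
Why: n-BuLi removes the C-2 hydrogen of the dithiane (Corey–Seebach polarity reversal of the future C4) and the tertiary carbanion 15 opens epoxide 14 by SN2 attack at its CH2 carbon, which makes the C3–C4 bond and sets free the C2 alkoxide 16; LiTMP then metalates the one ring hydrogen of ring A (C8, flanked by fluorine on C8a and the acetal oxygen on C7), LiF is lost on warming, and the tethered alkoxide adds to the C8/C8a aryne 18 at C8a to make the O1–C8a bond, the C8 aryllithium 19 being protonated on work-up. The closest known reaction types are the alkylation of 2-aryl-2-lithio-1,3-dithianes by terminal epoxides and the aryne cyclisation of a haloarene that carries a tethered alkoxide. Ring C closes by a 6-exo-dig addition of O1 to the aryne; addition at C8 is excluded because it would give a bridged ring, and the C7 oxygen polarises the aryne in the same sense. No new stereocentre is formed: C2 is taken over from 14 without its C–O bond being broken, and the descriptor changes from R to S only because the ranking of its substituents changes. The step needs attack at the terminal and not the benzylic epoxide carbon (favoured by the bulk of the tertiary carbanion and the absence of any Lewis acid stronger than the lithium cation), metalation of the dithiane before the ring (its hydrogen is the most acidic one in 11, and −78 °C keeps any ring-metalated material from losing fluoride), and ring metalation at C8 in the last stage (fluorine and acetal flanking). Keeping C4 as a dithioketal through the closure removes the retro-aldol and E1cB pathways by which a free beta-alkoxy ketone would lose the C2 configuration.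

Step 7
Reactants: 20 (2S)-2-(3,4-dimethoxyphenyl)-6-geranyl-5,7-bis(methoxymethoxy)spiro[chromane-4,2'-[1,3]dithiane]
Product: 21 (2S)-2-(3,4-dimethoxyphenyl)-6-geranyl-5,7-bis(methoxymethoxy)chroman-4-one
Conditions: MeI, CaCO3, MeCN/H2O, 45 °C
Reagents that add atoms: water, O
Why: Alkylative hydrolysis of the dithioketal (S-methylation, ring opening to a thionium ion that ring A stabilises strongly because O1 and the C5 and C7 oxygens are ortho and para to C4a, then capture by water); the buffered neutral medium should spare the MOM ethers, both alkenes and the C2 stereocentre.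

Step 8
Reactants: 21 (2S)-2-(3,4-dimethoxyphenyl)-6-geranyl-5,7-bis(methoxymethoxy)chroman-4-one
Product: 22 (2S)-2-(3,4-dimethoxyphenyl)-6-geranyl-5,7-dihydroxychroman-4-one
Conditions: HCl (3 M aq), MeOH, 40 °C
Reagents that add atoms: none
Why: Acid-catalysed acetal cleavage (methanolysis) of the two aryl MOM ethers; dilute acid at moderate temperature should neither open ring C (C2 stays S) nor cyclise the freed phenols onto the geranyl chain.

**Compound list**
1 | 5-fluorobenzene-1,3-diol (5-fluororesorcinol) | Oc1cc(O)cc(F)c1 | starting material
2 | 1-fluoro-3,5-bis(methoxymethoxy)benzene | COCOc1cc(F)cc(OCOC)c1 | intermediate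
3 | geranyl bromide, (2E)-1-bromo-3,7-dimethylocta-2,6-diene | BrC/C=C(\C)CCC=C(C)C | starting material
4 | [4-fluoro-2,6-bis(methoxymethoxy)phenyl]lithium (not isolated) | [Li]c1c(OCOC)cc(F)cc1OCOC | intermediate
5 | [4-fluoro-2,6-bis(methoxymethoxy)phenyl]copper (not isolated) | [Cu]c1c(OCOC)cc(F)cc1OCOC | intermediate
6 | 5-fluoro-2-geranyl-1,3-bis(methoxymethoxy)benzene | COCOc1cc(F)cc(OCOC)c1C/C=C(\C)CCC=C(C)C | intermediate
7 | 1,3-dithiane | C1CSCSC1 | starting material
8 | 2-chloro-1,3-dithiane (not isolated) | ClC1SCCCS1 | intermediate
9 | [6-fluoro-3-geranyl-2,4-bis(methoxymethoxy)phenyl]lithium (not isolated) | [Li]c1c(F)cc(OCOC)c(C/C=C(\C)CCC=C(C)C)c1OCOC | intermediate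
10 | [6-fluoro-3-geranyl-2,4-bis(methoxymethoxy)phenyl]magnesium bromide (not isolated) | Br[Mg]c1c(F)cc(OCOC)c(C/C=C(\C)CCC=C(C)C)c1OCOC | intermediate
11 | 2-[6-fluoro-3-geranyl-2,4-bis(methoxymethoxy)phenyl]-1,3-dithiane | COCOc1cc(F)c(C2SCCCS2)c(OCOC)c1C/C=C(\C)CCC=C(C)C | intermediate
12 | 2-chloro-1-(3,4-dimethoxyphenyl)ethan-1-one | COc1ccc(C(=O)CCl)cc1OC | starting material
13 | (1R)-2-chloro-1-(3,4-dimethoxyphenyl)ethan-1-ol | COc1ccc([C@@H](O)CCl)cc1OC | intermediate
14 | (2R)-2-(3,4-dimethoxyphenyl)oxirane | COc1ccc([C@@H]2CO2)cc1OC | intermediate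
15 | {2-[6-fluoro-3-geranyl-2,4-bis(methoxymethoxy)phenyl]-1,3-dithian-2-yl}lithium (not isolated) | [Li]C1(SCCCS1)c2c(F)cc(OCOC)c(C/C=C(\C)CCC=C(C)C)c2OCOC | intermediate
16 | lithium (1S)-1-(3,4-dimethoxyphenyl)-2-{2-[6-fluoro-3-geranyl-2,4-bis(methoxymethoxy)phenyl]-1,3-dithian-2-yl}ethan-1-olate (not isolated) | COc1ccc([C@@H](O[Li])CC2(SCCCS2)c3c(F)cc(OCOC)c(C/C=C(\C)CCC=C(C)C)c3OCOC)cc1OC | intermediate
17 | alkoxide 16 lithiated at the ring carbon between C–F and C–OMOM, the future C8 (not isolated) | COc1ccc([C@@H](O[Li])CC2(SCCCS2)c3c(F)c([Li])c(OCOC)c(C/C=C(\C)CCC=C(C)C)c3OCOC)cc1OC | intermediate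
18 | aryne formed from 17 by loss of LiF, triple bond between the future C8 and C8a (not isolated) | COc1ccc([C@@H](O[Li])CC2(SCCCS2)C3=C(OCOC)C(C/C=C(\C)CCC=C(C)C)=C(OCOC)C#C3)cc1OC | intermediate
19 | 8-lithio derivative of 20 (not isolated) | COc1ccc([C@@H]2CC3(SCCCS3)c4c(c([Li])c(OCOC)c(C/C=C(\C)CCC=C(C)C)c4OCOC)O2)cc1OC | intermediate
20 | (2S)-2-(3,4-dimethoxyphenyl)-6-geranyl-5,7-bis(methoxymethoxy)spiro[chromane-4,2'-[1,3]dithiane] | COc1ccc([C@@H]2CC3(SCCCS3)c4c(cc(OCOC)c(C/C=C(\C)CCC=C(C)C)c4OCOC)O2)cc1OC | intermediate
21 | (2S)-2-(3,4-dimethoxyphenyl)-6-geranyl-5,7-bis(methoxymethoxy)chroman-4-one | COc1ccc([C@@H]2CC(=O)c3c(cc(OCOC)c(C/C=C(\C)CCC=C(C)C)c3OCOC)O2)cc1OC | intermediate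
22 | (2S)-2-(3,4-dimethoxyphenyl)-6-geranyl-5,7-dihydroxychroman-4-one (CNP0268555.1) | COc1ccc([C@@H]2CC(=O)c3c(cc(O)c(C/C=C(\C)CCC=C(C)C)c3O)O2)cc1OC | target

**Step count and risks**
Total step count: 8. Longest linear sequence: 6 steps (1, 2, 3, 6, 7, 8); steps 4 and 5 form the second branch.

Steps most likely to fail:

1. Step 6. What may go wrong:
   - metalation of the ring next to fluorine during the first deprotonation, followed by premature fluoride loss;
   - attack at the benzylic epoxide carbon, or rearrangement of the electron-rich epoxide;
   - in the last stage, deprotonation of the benzylic and allylic CH2 of the geranyl chain instead of C8, or capture of the aryne by the amide base instead of the alkoxide.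

   Fallback: the union is stopped after the epoxide opening. Alkoxide 16 is quenched with NH4Cl (aq) at 0 °C and the alcohol (1S)-1-(3,4-dimethoxyphenyl)-2-{2-[6-fluoro-3-geranyl-2,4-bis(methoxymethoxy)phenyl]-1,3-dithian-2-yl}ethan-1-ol F1 is isolated. Ring C is then closed in a separate step by addition–elimination instead of through the aryne. The potassium alkoxide (KH, 18-crown-6, THF/DMPU, 70 °C) should displace fluoride from C8a directly, helped by the inductive effect of the two meta acetal oxygens and by the six-membered transition state (intramolecular SNAr of an alkoxide on a fluoroarene, a known way to chromans). C4 stays masked, so C2 is still protected. The fallback sets out from 16 and returns to the route at 20.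

2. Step 3. What may go wrong:
   - deprotonation of the benzylic and allylic CH2 of the geranyl chain instead of the ring;
   - loss of LiF from the aryllithium before it is trapped;
   - halogen–metal exchange at the chlorodithiane instead of substitution.

   Fallback: aryllithium 9 is quenched with DMF at −78 °C to give 6-fluoro-3-geranyl-2,4-bis(methoxymethoxy)benzaldehyde F2. The aldehyde is then thioacetalised with propane-1,3-dithiol and a catalytic amount of Hf(OTf)4 in CH2Cl2 at rt, conditions mild enough to keep the aryl MOM ethers. The fallback sets out from 9 and returns at 11.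

3. Step 2. What may go wrong:
   - metalation next to fluorine instead of between the two acetal oxygens (wrong position, and fluoride loss on warming);
   - allylic transposition (SN2′) in the copper-mediated allylation.

   Fallback: diol 1 is C-geranylated directly with geraniol on acidic alumina (ClCH2CH2Cl, reflux), a Friedel–Crafts-type allylation at the carbon between the two hydroxyls, which is ortho to both and para to fluorine. This gives 5-fluoro-2-geranylbenzene-1,3-diol F3, which is then protected with NaH and MOMCl in DMF. The fallback sets out from 1 and returns at 6.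

Further compounds
F1 | step 6 | (1S)-1-(3,4-dimethoxyphenyl)-2-{2-[6-fluoro-3-geranyl-2,4-bis(methoxymethoxy)phenyl]-1,3-dithian-2-yl}ethan-1-ol | COc1ccc([C@@H](O)CC2(SCCCS2)c3c(F)cc(OCOC)c(C/C=C(\C)CCC=C(C)C)c3OCOC)cc1OC
F2 | step 3 | 6-fluoro-3-geranyl-2,4-bis(methoxymethoxy)benzaldehyde | O=Cc1c(F)cc(OCOC)c(C/C=C(\C)CCC=C(C)C)c1OCOC
F3 | step 2 | 5-fluoro-2-geranylbenzene-1,3-diol | Oc1cc(F)cc(O)c1C/C=C(\C)CCC=C(C)C
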